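**Plan**
- Retrosynthetic cuts, in order: the O8–C(=O)Ar ester bond; the C4–CH3 bond (back to a ketal-masked C4 ketone); the C10 methyl (back to an ester); then C9–C10 and C5–C6 of the seven-membered ring, a [4+3] disconnection.
- Enabling feature (guaiane numbering): the cycloheptene ring C1/C5/C6/C7/C8/C9/C10 divides into the three-carbon unit C5–C1–C10, which sits on the cyclopentene as a vinylcarbene (C10 carbene carbon, C1=C5 alkene), and the four-carbon unit C6–C7–C8–C9, a butadiene that already carries O6, the isopropyl group and O8.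
- Forward: the five-membered ring is bought as 3-ethoxycyclopentenone and becomes diazoester 7 (steps 1–3); diene 13 is built from ethyl 3-methylbutanoate (steps 4–7); the seven-membered ring arises in step 8; steps 9–15 adjust C10, C7, C8 and C4; the vanilloyl ester is attached last (steps 16–18).
- Stereochemistry: C5 and C6 from Rh2(R-DOSP)4 and the stereospecific boat Cope shift (H5 and H6 cis); C7 by enolate protonation anti to the C6 ether; C8 by hydride delivery from the C6 hydroxyl; C4 by methyl addition anti to the C5–C6 bond.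

Key step: step 8

Convention: guaiane numbering throughout; α is the face of H5. The target has H5, H6, H7, O8 and the C4 methyl on the α face and O4, O6 and the isopropyl group on the β face, (4S,5S,6R,7S,8S).

Assumption: Rh2(R-DOSP)4 is taken to attack the siloxy alkene with the facial sense it shows with terminal alkenes (carbenoid donor and alkene substituent cis, 1S,2R series of 1,2-diarylcyclopropanecarboxylates). On that basis it should give the (5S,6S) cycloadduct; if the siloxy diene responds in the opposite sense, Rh2(S-DOSP)4 is used and nothing else changes.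

**Step 1**
Reactants: 1 3-ethoxycyclopent-2-en-1-one; 2 methyl acetate
Product: 5 methyl 2-(3-oxocyclopent-1-en-1-yl)acetate, via lithium enolate of methyl acetate 3 (not isolated), via tertiary alkoxide adduct 4 (not isolated)
Conditions: LiN(iPr)2, THF, −78 °C; then 1, −78 °C; then 1 M aq. HCl, 0 °C → rt
Reagents that add atoms: water, O
Why: 1,2-addition of the ester enolate to the vinylogous ester carbonyl, followed by acid hydrolysis of the enol ether and loss of water (Stork–Danheiser transposition), should give the 3-substituted cyclopentenone with the alkene in the stable endocyclic enone position.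

**Step 2**
Reactants: 5 methyl 2-(3-oxocyclopent-1-en-1-yl)acetate
Product: 6 methyl 2-(1,4-dioxaspiro[4.4]non-6-en-7-yl)acetate
Conditions: (Me3SiOCH2)2, Me3SiOTf (5 mol %), CH2Cl2, −78 → −20 °C; pyridine quench
Reagents that add atoms: 1,2-bis(trimethylsilyloxy)ethane, C[Si](C)(C)OCCO[Si](C)(C)C
Why: Noyori ketalization with the bis-silyl glycol ether is aprotic and run cold, so the enone should be converted to its dioxolane without the alkene migrating out of the C6=C7 position of the spirocycle.

**Step 3**
Reactants: 6 methyl 2-(1,4-dioxaspiro[4.4]non-6-en-7-yl)acetate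
Product: 7 methyl 2-diazo-2-(1,4-dioxaspiro[4.4]non-6-en-7-yl)acetate
Conditions: 4-acetamidobenzenesulfonyl azide, DBU, MeCN, 0 °C
Reagents that add atoms: 4-acetamidobenzenesulfonyl azide, CC(=O)Nc1ccc(cc1)S(=O)(=O)N=[N+]=[N-]
Why: Regitz diazo transfer to a β,γ-unsaturated ester with a sulfonyl azide and DBU is the standard entry to vinyldiazoacetates, the α-CH2 flanked by ester and alkene being acidic enough for the amidine base.

**Step 4**
Reactants: 8 ethyl 3-methylbutanoate
Product: 9 ethyl 2-formyl-3-methylbutanoate (in equilibrium with its hydroxymethylene tautomer)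
Conditions: NaH, HCO2Et, Et2O (cat. EtOH), 0 °C → rt; then cold 1 M aq. HCl
Reagents that add atoms: ethyl formate, CCOC=O
Why: crossed Claisen condensation with the non-enolizable formate is driven to completion by formation of the stabilized enolate of the formyl ester.

**Step 5**
Reactants: 9 ethyl 2-formyl-3-methylbutanoate
Product: 10 ethyl (E)-2-isopropyl-3-(4-methoxybenzyloxy)prop-2-enoate (ester and benzyloxy group trans)
Conditions: 4-methoxybenzyl chloride, K2CO3, DMF, 40 °C
Reagents that add atoms: 4-methoxybenzyl chloride, COc1ccc(CCl)cc1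
Why: O-alkylation of the dissociated potassium enolate in DMF is expected because C-alkylation would build a quaternary carbon next to isopropyl, and the E β-alkoxyacrylate with alkoxy trans to the ester is the favoured isomer in this class, which fixes the geometry later needed at C6=C7.

**Step 6**
Reactants: 10 ethyl (E)-2-isopropyl-3-(4-methoxybenzyloxy)prop-2-enoate
Product: 12 (E)-3-isopropyl-4-(4-methoxybenzyloxy)but-3-en-2-one, via α-silyl ketone 11 (not isolated)
Conditions: Me3SiCH2Li (2.3 equiv), THF/pentane, −78 → 0 °C; then MeOH, rt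
Reagents that add atoms: (trimethylsilyl)methyllithium, [Li]C[Si](C)(C)C
Why: ester-to-methyl-ketone conversion with Me3SiCH2Li, in which the first adduct collapses to an α-silyl ketone that the second equivalent deprotonates at once and so shields from over-addition, methanol then cleaving the C–Si bond.

**Step 7**
Reactants: 12 (E)-3-isopropyl-4-(4-methoxybenzyloxy)but-3-en-2-one
Product: 13 (E)-2-(tert-butyldimethylsilyloxy)-3-isopropyl-4-(4-methoxybenzyloxy)buta-1,3-diene
Conditions: tBuMe2SiOTf, Et3N, CH2Cl2, 0 °C
Reagents that add atoms: tert-butyldimethylsilyl triflate, CC(C)(C)[Si](C)(C)OS(=O)(=O)C(F)(F)F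
Why: soft enolization and O-silylation of the vinylogous ester, whose only enolizable position is the methyl group, should give the 1-alkoxy-3-siloxy diene with the E enol ether untouched.

**Step 8**
Reactants: 7 methyl 2-diazo-2-(1,4-dioxaspiro[4.4]non-6-en-7-yl)acetate; 13 (E)-2-(tert-butyldimethylsilyloxy)-3-isopropyl-4-(4-methoxybenzyloxy)buta-1,3-diene
Product: 15 methyl (5S,6S)-8-(tert-butyldimethylsilyloxy)-4,4-ethylenedioxy-6-(4-methoxybenzyloxy)-15-norguaia-1(10),7-dien-14-oate (H5 and H6 cis), via cis-divinylcyclopropane 14 (not isolated)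
Conditions: Rh2(R-DOSP)4 (1 mol %), hexanes, −40 °C, slow addition of 7 to 13 (1.5 equiv); then 25 → 50 °C
Reagents that add atoms: none
Why: Rh2(R-DOSP)4 turns 7 into a donor/acceptor carbenoid (C10 the carbene carbon, C1=C5 the vinyl donor) that cyclopropanates the terminal siloxy alkene C9=C8 of 13, and the cis-divinylcyclopropane 14 then undergoes a [3,3]-sigmatropic (Cope) shift through a boat transition state, the closest known reaction type being the dirhodium-catalysed tandem cyclopropanation/Cope [4+3] annulation of vinyldiazoacetates with dienes. The transient three-membered ring closes by [2+1] carbene transfer (C9–C10 and C8–C10), and the seven-membered ring closes when C5–C6 forms as C8–C10 breaks, release of cyclopropane strain making the ring expansion irreversible. C5 and C6 are the only new stereocentres: their absolute configuration is set by the catalyst through the configuration of 14, which the stereospecific Cope shift transfers, and their cis relation follows from the ring-held geometry of the cyclopentenyl alkene and the E geometry of the benzyloxy enol ether, both of which put hydrogen on the inside of the boat. The step needs site selectivity for the 1,1-disubstituted siloxy alkene over the trisubstituted benzyloxy alkene, which the reluctance of donor/acceptor carbenoids to attack trisubstituted alkenes should secure, and it needs the two alkenyl groups cis on the cyclopropane, which the usual placement of the alkene π-substituent next to the carbenoid donor should provide (a trans isomer could still converge on warming through reversible opening of the siloxy/ester-substituted ring). A non-polar hydrocarbon solvent and low temperature keep the reaction on the concerted cyclopropanation path and away from zwitterionic [3+2] products.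

**Step 9**
Reactants: 15 cycloadduct methyl ester
Product: 16 (5S,6S)-8-(tert-butyldimethylsilyloxy)-4,4-ethylenedioxy-6-(4-methoxybenzyloxy)-15-norguaia-1(10),7-dien-14-ol
Conditions: iBu2AlH (2.5 equiv), CH2Cl2, −78 °C; aq. KNaC4H4O6 work-up
Reagents that add atoms: none
Why: 1,2-reduction of the tetrasubstituted enoate by the aluminium hydride at −78 °C should give the allylic alcohol while the dioxolane, the benzyl ether and the hindered silyl enol ether (which keeps C8 masked) are inert.

**Step 10**
Reactants: 16 allylic alcohol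
Product: 18 (5S,6S)-8-(tert-butyldimethylsilyloxy)-4,4-ethylenedioxy-6-(4-methoxybenzyloxy)-15-norguaia-1(10),7-diene, via allylic mesylate 17 (not isolated)
Conditions: (MeSO2)2O, Et3N, THF, −40 °C; then LiBHEt3, −40 → 0 °C
Reagents that add atoms: none
Why: activation as the primary allylic mesylate and SN2 displacement by the strong hydride donor LiBHEt3 should give the C10 methyl group, SN2′ attack being blocked because the γ-carbon C1 is fully substituted.

**Step 11**
Reactants: 18 silyl enol ether
Product: 19 (5S,6R,7S)-4,4-ethylenedioxy-6-(4-methoxybenzyloxy)-15-norguai-1(10)-en-8-one (isopropyl β, cis to O6; H7 α)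
Conditions: Bu4NF, AcOH, THF, −40 → 0 °C
Reagents that add atoms: none
Why: fluoride cleavage of the silyl enol ether and kinetic protonation of the enolate by acetic acid on the α face, anti to the C6 ether that A(1,2) strain with the isopropyl group forces pseudo-axial, should set C7 with H7 cis to H6, the buffer suppressing epimerization and β-elimination.

**Step 12**
Reactants: 19 benzyl-protected ketone
Product: 20 (5S,6R,7S)-4,4-ethylenedioxy-6-hydroxy-15-norguai-1(10)-en-8-one
Conditions: DDQ, CH2Cl2/pH 7 phosphate buffer, 0 °C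
Reagents that add atoms: none
Why: oxidative cleavage of the 4-methoxybenzyl ether by DDQ (hydride abstraction, then hydrolysis of the oxocarbenium ion) under buffered conditions should leave the ketone, the dioxolane and the unactivated tetrasubstituted alkene alone.

**Step 13**
Reactants: 20 β-hydroxy ketone
Product: 21 (5S,6R,7R,8S)-4,4-ethylenedioxy-15-norguai-1(10)-ene-6,8-diol (6β-OH, 8α-OH)
Conditions: Me4NBH(OAc)3, MeCN/AcOH (1:1), −30 → −20 °C
Reagents that add atoms: none
Why: Evans–Saksena reduction, in which the C6 hydroxyl exchanges onto boron and delivers hydride intramolecularly to the β face of the C8 ketone, should give the 1,3-anti diol with the new hydroxyl α and trans to the isopropyl group.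

**Step 14**
Reactants: 21 diol ketal
Product: 22 (5S,6R,7R,8S)-6,8-dihydroxy-15-norguai-1(10)-en-4-one
Conditions: pyridinium 4-toluenesulfonate (0.2 equiv), acetone/H2O (4:1), 40 °C
Reagents that add atoms: water, O
Why: acid-catalysed ketal hydrolysis with the weakest acid that opens a cyclopentanone dioxolane, the way β,γ-unsaturated ketones with a tetrasubstituted alkene are liberated, so that enolization toward C5 stays slow and C1=C10 is not drawn into conjugation.

**Step 15**
Reactants: 22 keto diol
Product: 23 (4S,5S,6R,7R,8S)-guai-1(10)-ene-4,6,8-triol (4-methyl α, 4-OH β)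
Conditions: MeLi/CeCl3 (4 equiv, premixed), THF, −78 °C; aq. NH4Cl
Reagents that add atoms: methyllithium, C[Li]
Why: organocerium addition, in which the weakly basic MeCeCl2 adds to the enolizable β,γ-unsaturated cyclopentanone without deprotonating C5 and attacks from the α face, anti to the C5–C6 bond along which the seven-membered ring leaves the cyclopentanone plane, making the methyl α and the hydroxyl β.

**Step 16**
Reactants: 24 vanillic acid
Product: 26 4-(tert-butyldimethylsilyloxy)-3-methoxybenzoic acid, via bis-silylated vanillate 25 (not isolated)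
Conditions: tBuMe2SiCl (2.4 equiv), imidazole, DMF, rt; then AcOH/THF/H2O (3:1:1), rt
Reagents that add atoms: tert-butyldimethylsilyl chloride, CC(C)(C)[Si](C)(C)Cl
Why: exhaustive silylation followed by selective hydrolysis of the labile silyl ester should leave the phenol masked as its aryl silyl ether and free the acid for coupling.

**Step 17**
Reactants: 23 triol; 26 4-(tert-butyldimethylsilyloxy)-3-methoxybenzoic acid
Product: 27 (4S,5S,6R,7S,8S)-4,6-dihydroxyguai-1(10)-en-8-yl 4-(tert-butyldimethylsilyloxy)-3-methoxybenzoate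
Conditions: 26 (1.1 equiv), N,N'-dicyclohexylcarbodiimide, 4-dimethylaminopyridine (0.2 equiv), CH2Cl2, 0 °C → rt
Reagents that add atoms: none
Why: Steglich esterification should acylate the C8 hydroxyl, which has a CH2 neighbour, in preference to the C6 hydroxyl wedged between the ring fusion and the cis isopropyl group and to the tertiary C4 hydroxyl.

**Step 18**
Reactants: 27 silyl-protected vanillate
Product: 28 (4S,5S,6R,7S,8S)-4,6-dihydroxyguai-1(10)-en-8-yl 4-hydroxy-3-methoxybenzoate (CNP0299353.1)
Conditions: Bu4NF, AcOH, THF, 0 °C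
Reagents that add atoms: none
Why: fluoride desilylation of the aryl silyl ether is fast because phenoxide leaves silicon readily, and acetic acid buffering should prevent acyl migration or ester cleavage.

**Compound list**
1 | 3-ethoxycyclopent-2-en-1-one | CCOC1=CC(=O)CC1 | starting material
2 | methyl acetate | COC(C)=O | starting material
3 | lithium enolate of methyl acetate | C=C(OC)O[Li] | intermediate
4 | methyl 2-(3-ethoxy-1-hydroxycyclopent-2-en-1-yl)acetate (racemic, present as its lithium alkoxide) | CCOC1=CC(O)(CC(=O)OC)CC1 | intermediate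
5 | methyl 2-(3-oxocyclopent-1-en-1-yl)acetate | COC(=O)CC1=CC(=O)CC1 | intermediate
6 | methyl 2-(1,4-dioxaspiro[4.4]non-6-en-7-yl)acetate | COC(=O)CC1=CC2(CC1)OCCO2 | intermediate
7 | methyl 2-diazo-2-(1,4-dioxaspiro[4.4]non-6-en-7-yl)acetate | COC(=O)C(=[N+]=[N-])C1=CC2(CC1)OCCO2 | intermediate
8 | ethyl 3-methylbutanoate | CCOC(=O)CC(C)C | starting material
9 | ethyl 2-formyl-3-methylbutanoate | CCOC(=O)C(C=O)C(C)C | intermediate
10 | ethyl (E)-2-isopropyl-3-(4-methoxybenzyloxy)prop-2-enoate | CCOC(=O)/C(C(C)C)=C/OCc1ccc(OC)cc1 | intermediate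
11 | (E)-3-isopropyl-4-(4-methoxybenzyloxy)-1-(trimethylsilyl)but-3-en-2-one (present as its lithium enolate) | C[Si](C)(C)CC(=O)/C(C(C)C)=C/OCc1ccc(OC)cc1 | intermediate
12 | (E)-3-isopropyl-4-(4-methoxybenzyloxy)but-3-en-2-one | CC(=O)/C(C(C)C)=C/OCc1ccc(OC)cc1 | intermediate
13 | (E)-2-(tert-butyldimethylsilyloxy)-3-isopropyl-4-(4-methoxybenzyloxy)buta-1,3-diene | C=C(O[Si](C)(C)C(C)(C)C)/C(C(C)C)=C/OCc1ccc(OC)cc1 | intermediate
14 | methyl (1R,2S)-2-(tert-butyldimethylsilyloxy)-1-(1,4-dioxaspiro[4.4]non-6-en-7-yl)-2-[(E)-1-(4-methoxybenzyloxy)-3-methylbut-1-en-2-yl]cyclopropane-1-carboxylate (the two alkenyl groups cis) | COC(=O)[C@@]1(C2=CC3(CC2)OCCO3)C[C@]1(O[Si](C)(C)C(C)(C)C)/C(C(C)C)=C/OCc1ccc(OC)cc1 | intermediate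
15 | methyl (5S,6S)-8-(tert-butyldimethylsilyloxy)-4,4-ethylenedioxy-6-(4-methoxybenzyloxy)-15-norguaia-1(10),7-dien-14-oate | COC(=O)C1=C2CCC3(OCCO3)[C@@H]2[C@H](OCc4ccc(OC)cc4)C(C(C)C)=C(O[Si](C)(C)C(C)(C)C)C1 | intermediate
16 | (5S,6S)-8-(tert-butyldimethylsilyloxy)-4,4-ethylenedioxy-6-(4-methoxybenzyloxy)-15-norguaia-1(10),7-dien-14-ol | OCC1=C2CCC3(OCCO3)[C@@H]2[C@H](OCc4ccc(OC)cc4)C(C(C)C)=C(O[Si](C)(C)C(C)(C)C)C1 | intermediate
17 | 14-methanesulfonate of 16 | CS(=O)(=O)OCC1=C2CCC3(OCCO3)[C@@H]2[C@H](OCc4ccc(OC)cc4)C(C(C)C)=C(O[Si](C)(C)C(C)(C)C)C1 | intermediate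
18 | (5S,6S)-8-(tert-butyldimethylsilyloxy)-4,4-ethylenedioxy-6-(4-methoxybenzyloxy)-15-norguaia-1(10),7-diene | CC1=C2CCC3(OCCO3)[C@@H]2[C@H](OCc4ccc(OC)cc4)C(C(C)C)=C(O[Si](C)(C)C(C)(C)C)C1 | intermediate
19 | (5S,6R,7S)-4,4-ethylenedioxy-6-(4-methoxybenzyloxy)-15-norguai-1(10)-en-8-one | CC1=C2CCC3(OCCO3)[C@@H]2[C@H](OCc4ccc(OC)cc4)[C@H](C(C)C)C(=O)C1 | intermediate
20 | (5S,6R,7S)-4,4-ethylenedioxy-6-hydroxy-15-norguai-1(10)-en-8-one | CC1=C2CCC3(OCCO3)[C@@H]2[C@H](O)[C@H](C(C)C)C(=O)C1 | intermediate
21 | (5S,6R,7R,8S)-4,4-ethylenedioxy-15-norguai-1(10)-ene-6,8-diol | CC1=C2CCC3(OCCO3)[C@@H]2[C@H](O)[C@H](C(C)C)[C@@H](O)C1 | intermediate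
22 | (5S,6R,7R,8S)-6,8-dihydroxy-15-norguai-1(10)-en-4-one | CC1=C2CCC(=O)[C@@H]2[C@H](O)[C@H](C(C)C)[C@@H](O)C1 | intermediate
23 | (4S,5S,6R,7R,8S)-guai-1(10)-ene-4,6,8-triol | CC1=C2CC[C@](C)(O)[C@@H]2[C@H](O)[C@H](C(C)C)[C@@H](O)C1 | intermediate
24 | vanillic acid (4-hydroxy-3-methoxybenzoic acid) | COc1cc(C(=O)O)ccc1O | starting material
25 | tert-butyldimethylsilyl 4-(tert-butyldimethylsilyloxy)-3-methoxybenzoate | COc1cc(C(=O)O[Si](C)(C)C(C)(C)C)ccc1O[Si](C)(C)C(C)(C)C | intermediate
26 | 4-(tert-butyldimethylsilyloxy)-3-methoxybenzoic acid | COc1cc(C(=O)O)ccc1O[Si](C)(C)C(C)(C)C | intermediate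
27 | (4S,5S,6R,7S,8S)-4,6-dihydroxyguai-1(10)-en-8-yl 4-(tert-butyldimethylsilyloxy)-3-methoxybenzoate | COc1cc(C(=O)O[C@H]2CC(C)=C3CC[C@](C)(O)[C@@H]3[C@H](O)[C@@H]2C(C)C)ccc1O[Si](C)(C)C(C)(C)C | intermediate
28 | (4S,5S,6R,7S,8S)-4,6-dihydroxyguai-1(10)-en-8-yl 4-hydroxy-3-methoxybenzoate (CNP0299353.1) | COc1cc(C(=O)O[C@H]2CC(C)=C3CC[C@](C)(O)[C@@H]3[C@H](O)[C@@H]2C(C)C)ccc1O | target

**Step count and risks**
Total: 18 steps. Longest linear sequence: 14 steps, from ethyl 3-methylbutanoate 8 to 28 (steps 4–15, 17 and 18).

Step 8. The catalyst may discriminate poorly between the enantiofaces at the 1,1-disubstituted siloxy alkene, or reversible opening of the siloxy/ester-substituted cyclopropane may erode the selectivity before the Cope shift. The fallback moves stereocontrol to a covalently bound auxiliary whose diastereomers can be separated. It sets out from ketal ester 6: saponification (LiOH, THF/H2O) should give 2-(1,4-dioxaspiro[4.4]non-6-en-7-yl)acetic acid F1. Coupling with (R)-pantolactone (carbodiimide, 4-dimethylaminopyridine) gives the (R)-pantolactonyl ester F2, the antipode taken to match the sense of Rh2(R-DOSP)4. Diazo transfer (sulfonyl azide, DBU) gives the pantolactonyl diazoester F3. Reaction with diene 13 under the achiral catalyst Rh2(O2CC7H15)4 in hexanes gives the pantolactonyl cycloadduct F4, which is purified as a single diastereomer. Excess iBu2AlH (−78 → 0 °C) cleaves the auxiliary and returns to the route at allylic alcohol 16.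

Step 11. Protonation of the C7 enolate may show poor facial selectivity, the new centre may epimerize, or the C6 ether may be lost by β-elimination. The fallback sets C7 and C8 together by a syn hydroboration instead of protonation and reduction. It sets out from silyl enol ether 18: CsF and PhNTf2 in dimethoxyethane should convert it regiospecifically into the C7=C8 vinyl triflate F5. Formate reduction (Pd(OAc)2, PPh3, Bu3N, HCO2H, DMF, 60 °C) gives the trisubstituted C7=C8 alkene F6. BH3·THF (0 °C) followed by NaOH/H2O2 places boron on the less substituted C8 and adds H7 and O8 cis, from the α face anti to the allylic C6 ether and in preference to the tetrasubstituted C1=C10 alkene, giving the 8α-alcohol with the 6-benzyl ether F7. DDQ in buffered wet CH2Cl2 then removes the 4-methoxybenzyl group and returns to the route at diol 21, so that steps 11–13 are bypassed.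

Step 17. Site selectivity of the acylation may be incomplete, with ester formation at O6 or at both secondary hydroxyls. The fallback masks O4 and O6 temporarily as a tether. It sets out from triol 23: PhB(OH)2 in toluene with azeotropic removal of water should form the cyclic 4,6-O-phenylboronate F8 from the two syn β-hydroxyls, since the trans 6,8-pair cannot be bridged. Carbodiimide/4-dimethylaminopyridine coupling with acid 26 then acylates the only free hydroxyl and gives the 8-O-acylated phenylboronate F9. Transesterification with pinacol during work-up releases the boron and returns to the route at ester 27.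

**Further compounds**
F1 | step 8 | 2-(1,4-dioxaspiro[4.4]non-6-en-7-yl)acetic acid | OC(=O)CC1=CC2(CC1)OCCO2
F2 | step 8 | (R)-pantolactonyl 2-(1,4-dioxaspiro[4.4]non-6-en-7-yl)acetate | O=C(CC1=CC2(CC1)OCCO2)O[C@H]1C(=O)OCC1(C)C
F3 | step 8 | (R)-pantolactonyl 2-diazo-2-(1,4-dioxaspiro[4.4]non-6-en-7-yl)acetate | [N-]=[N+]=C(C(=O)O[C@H]1C(=O)OCC1(C)C)C1=CC2(CC1)OCCO2
F4 | step 8 | (R)-pantolactonyl ester analogue of cycloadduct 15 | O=C(O[C@H]1C(=O)OCC1(C)C)C1=C2CCC3(OCCO3)[C@@H]2[C@H](OCc4ccc(OC)cc4)C(C(C)C)=C(O[Si](C)(C)C(C)(C)C)C1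
F5 | step 11 | (5S,6S)-4,4-ethylenedioxy-6-(4-methoxybenzyloxy)-15-norguaia-1(10),7-dien-8-yl triflate | CC1=C2CCC3(OCCO3)[C@@H]2[C@H](OCc4ccc(OC)cc4)C(C(C)C)=C(OS(=O)(=O)C(F)(F)F)C1
F6 | step 11 | (5S,6S)-4,4-ethylenedioxy-6-(4-methoxybenzyloxy)-15-norguaia-1(10),7-diene | CC1=C2CCC3(OCCO3)[C@@H]2[C@H](OCc4ccc(OC)cc4)C(C(C)C)=CC1
F7 | step 11 | (5S,6R,7R,8S)-4,4-ethylenedioxy-6-(4-methoxybenzyloxy)-15-norguai-1(10)-en-8-ol | CC1=C2CCC3(OCCO3)[C@@H]2[C@H](OCc4ccc(OC)cc4)[C@H](C(C)C)[C@@H](O)C1
F8 | step 17 | 4,6-O-phenylboronate of triol 23 | CC1=C2CC[C@]3(C)OB(c4ccccc4)O[C@@H]([C@H]23)[C@H](C(C)C)[C@@H](O)C1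
F9 | step 17 | 4,6-O-phenylboronate of ester 27 | CC1=C2CC[C@]3(C)OB(c4ccccc4)O[C@@H]([C@H]23)[C@H](C(C)C)[C@@H](OC(=O)c2ccc(O[Si](C)(C)C(C)(C)C)c(OC)c2)C1
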